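**Retrosynthetic overview**
- Ring C is closed last: a one-carbon unit (the isoflavone C2) is condensed onto a 2-hydroxydeoxybenzoin, and the ring A ortho-OH closes the pyranone while the ring B phenol is still a TIPS ether.
- Key disconnection: the C3–C1' bond (deoxybenzoin CH2–aryl). Both carbons are nucleophilic by nature, so the ketone α-carbon is inverted to an enolonium (α-keto-λ3-iodane from a silyl enol ether and trivalent iodine) and captured by the arene C–H.
- Ring A partner: phloroacetophenone, persilylated in one operation (phenol protection plus silyl enol ether).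
- Ring B partner: 3,5-dimethoxyphenol, silylated, lithiated between the two methoxy groups and prenylated; it is symmetric, so its two free positions are equivalent.
- Rings A and B are bought as benzenes; only ring C is built.

Assumption: the target has no stereocentre and no stereogenic double bond, so it is one achiral compound and no stereocontrol is needed.

**Step 1**
Reactants: 1 3,5-dimethoxyphenol; 2 chlorotri(propan-2-yl)silane (TIPSCl)
Product: 3 (3,5-dimethoxyphenoxy)tri(propan-2-yl)silane
Conditions: imidazole, DMF, rt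
Reagents that add atoms: chlorotri(propan-2-yl)silane 2, CC(C)[Si](Cl)(C(C)C)C(C)C
Why: Imidazole-promoted O-silylation of a phenol; the bulky TIPS ether resists n-BuLi and is a poor ortho-director, which sets up the regiochemistry of step 2.

**Step 2**
Reactants: 3 (3,5-dimethoxyphenoxy)tri(propan-2-yl)silane; 4 1-bromo-3-methylbut-2-ene (prenyl bromide)
Product: 6 [3,5-dimethoxy-4-(3-methylbut-2-en-1-yl)phenoxy]tri(propan-2-yl)silane, via aryllithium 5 (not isolated)
Conditions: n-BuLi, TMEDA, THF, 0 °C; then CuBr·SMe2 (10 mol%), prenyl bromide, −78 °C → rt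
Reagents that add atoms: 1-bromo-3-methylbut-2-ene 4, CC(C)=CCBr
Why: Directed ortho-metalation, in which the two methoxy groups jointly direct lithiation to the carbon between them, followed by copper-catalysed allylic substitution that gives the linear (SN2) prenyl arene.

**Step 3**
Reactants: 7 1-(2,4,6-trihydroxyphenyl)ethan-1-one (phloroacetophenone, dried); 8 tert-butyldimethylsilyl trifluoromethanesulfonate (TBSOTf)
Product: 9 tert-butyl(dimethyl){1-[2,4,6-tris(tert-butyldimethylsilyloxy)phenyl]ethenyloxy}silane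
Conditions: TBSOTf (4.6 equiv), Et3N, CH2Cl2, 0 °C → rt
Reagents that add atoms: tert-butyldimethylsilyl trifluoromethanesulfonate 8, CC(C)(C)[Si](C)(C)OS(=O)(=O)C(F)(F)F
Why: Exhaustive soft silylation (silyl triflate/amine) protects the three phenols and converts the methyl ketone, enolisable on one side only, into its silyl enol ether in the same operation.

**Step 4**
Reactants: 9 tert-butyl(dimethyl){1-[2,4,6-tris(tert-butyldimethylsilyloxy)phenyl]ethenyloxy}silane (1.25 equiv); 6 [3,5-dimethoxy-4-(3-methylbut-2-en-1-yl)phenoxy]tri(propan-2-yl)silane (1.0 equiv)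
Product: 12 2-[2,4-dimethoxy-3-(3-methylbut-2-en-1-yl)-6-(triisopropylsilyloxy)phenyl]-1-(2,4,6-trihydroxyphenyl)ethan-1-one, via enolonium tosylate 10 (not isolated), via silylated deoxybenzoin 11 (not isolated)
Conditions: PhI(OH)OTs (1.2 equiv), BF3·OEt2, CH2Cl2, −78 °C, 5 min; then 6, −78 → −20 °C; aq. NaHCO3; crude, KHF2, MeOH, rt
Reagents that add atoms: none
Why: Proposed new method: Koser's reagent (trivalent iodine) activated by BF3 turns the silyl enol ether into an enolonium (an α-keto-λ3-iodane, i.e. an α-carbonyl cation equivalent with PhI as leaving group) whose primary CH2 carries no β-hydrogen and is attacked in a Friedel–Crafts-type SN2/SN2' step by one of the two equivalent free positions of symmetric arene 6 (ortho/para to three oxygen donors), so one regioisomer forms and no stereocentre arises; the closest known reaction type is the transition-metal-free α-arylation of ketone enolonium species (from TMS enol ethers with PhI(OH)OTs/BF3·OEt2) with indoles and pyrroles, and KHF2/MeOH then cleaves the three acyl-activated aryl TBS ethers faster than the electron-rich aryl TIPS ether.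

**Step 5**
Reactants: 12 2-[2,4-dimethoxy-3-(3-methylbut-2-en-1-yl)-6-(triisopropylsilyloxy)phenyl]-1-(2,4,6-trihydroxyphenyl)ethan-1-one; 13 tert-butoxybis(dimethylamino)methane (Bredereck's reagent)
Product: 16 5,7-dihydroxy-3-[6-hydroxy-2,4-dimethoxy-3-(3-methylbut-2-en-1-yl)phenyl]-4H-chromen-4-one (target), via enaminone 14 (not isolated), via TIPS-protected isoflavone 15 (not isolated)
Conditions: t-BuOCH(NMe2)2 (5 equiv), THF, 60 °C; AcOH, rt; then TBAF, 0 °C → rt
Reagents that add atoms: tert-butoxybis(dimethylamino)methane 13, CN(C)C(OC(C)(C)C)N(C)C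
Why: Bredereck aminomethylenation of the deoxybenzoin CH2 followed by addition–elimination ring closure by the chelated ring A ortho-OH (the classical deoxybenzoin-to-isoflavone synthesis, without the O-methylation seen with DMF dimethyl acetal) closes ring C while the ring B oxygen is still silylated, so no benzofuran can form, and buffered fluoride then removes the TIPS group.

**Compound list**
1 | 3,5-dimethoxyphenol | COc1cc(O)cc(OC)c1 | starting material
2 | chlorotri(propan-2-yl)silane (TIPSCl) | CC(C)[Si](Cl)(C(C)C)C(C)C | starting material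
3 | (3,5-dimethoxyphenoxy)tri(propan-2-yl)silane | COc1cc(OC)cc(O[Si](C(C)C)(C(C)C)C(C)C)c1 | intermediate
4 | 1-bromo-3-methylbut-2-ene (prenyl bromide) | CC(C)=CCBr | starting material
5 | [2,6-dimethoxy-4-(triisopropylsilyloxy)phenyl]lithium | [Li]c1c(OC)cc(O[Si](C(C)C)(C(C)C)C(C)C)cc1OC | intermediate
6 | [3,5-dimethoxy-4-(3-methylbut-2-en-1-yl)phenoxy]tri(propan-2-yl)silane | COc1cc(O[Si](C(C)C)(C(C)C)C(C)C)cc(OC)c1CC=C(C)C | intermediate
7 | 1-(2,4,6-trihydroxyphenyl)ethan-1-one (phloroacetophenone) | CC(=O)c1c(O)cc(O)cc1O | starting material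
8 | tert-butyldimethylsilyl trifluoromethanesulfonate (TBSOTf) | CC(C)(C)[Si](C)(C)OS(=O)(=O)C(F)(F)F | starting material
9 | tert-butyl(dimethyl){1-[2,4,6-tris(tert-butyldimethylsilyloxy)phenyl]ethenyloxy}silane | C=C(O[Si](C)(C)C(C)(C)C)c1c(O[Si](C)(C)C(C)(C)C)cc(O[Si](C)(C)C(C)(C)C)cc1O[Si](C)(C)C(C)(C)C | intermediate
10 | {2-oxo-2-[2,4,6-tris(tert-butyldimethylsilyloxy)phenyl]ethyl}(phenyl)-λ3-iodanyl 4-methylbenzenesulfonate (enolonium, drawn carbon-bound) | Cc1ccc(cc1)S(=O)(=O)OI(CC(=O)c1c(O[Si](C)(C)C(C)(C)C)cc(O[Si](C)(C)C(C)(C)C)cc1O[Si](C)(C)C(C)(C)C)c1ccccc1 | intermediate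
11 | 2-[2,4-dimethoxy-3-(3-methylbut-2-en-1-yl)-6-(triisopropylsilyloxy)phenyl]-1-[2,4,6-tris(tert-butyldimethylsilyloxy)phenyl]ethan-1-one | O=C(Cc1c(OC)c(CC=C(C)C)c(OC)cc1O[Si](C(C)C)(C(C)C)C(C)C)c1c(O[Si](C)(C)C(C)(C)C)cc(O[Si](C)(C)C(C)(C)C)cc1O[Si](C)(C)C(C)(C)C | intermediate
12 | 2-[2,4-dimethoxy-3-(3-methylbut-2-en-1-yl)-6-(triisopropylsilyloxy)phenyl]-1-(2,4,6-trihydroxyphenyl)ethan-1-one | O=C(Cc1c(OC)c(CC=C(C)C)c(OC)cc1O[Si](C(C)C)(C(C)C)C(C)C)c1c(O)cc(O)cc1O | intermediate
13 | tert-butoxybis(dimethylamino)methane (Bredereck's reagent) | CN(C)C(OC(C)(C)C)N(C)C | starting material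
14 | 3-(dimethylamino)-2-[2,4-dimethoxy-3-(3-methylbut-2-en-1-yl)-6-(triisopropylsilyloxy)phenyl]-1-(2,4,6-trihydroxyphenyl)prop-2-en-1-one (double-bond geometry not controlled) | CN(C)C=C(C(=O)c1c(O)cc(O)cc1O)c1c(OC)c(CC=C(C)C)c(OC)cc1O[Si](C(C)C)(C(C)C)C(C)C | intermediate
15 | 3-[2,4-dimethoxy-3-(3-methylbut-2-en-1-yl)-6-(triisopropylsilyloxy)phenyl]-5,7-dihydroxy-4H-chromen-4-one | COc1cc(O[Si](C(C)C)(C(C)C)C(C)C)c(-c2coc3cc(O)cc(O)c3c2=O)c(OC)c1CC=C(C)C | intermediate
16 | 5,7-dihydroxy-3-[6-hydroxy-2,4-dimethoxy-3-(3-methylbut-2-en-1-yl)phenyl]-4H-chromen-4-one | COc1cc(O)c(-c2coc3cc(O)cc(O)c3c2=O)c(OC)c1CC=C(C)C | target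

**Totals**
Total step count: 5. Longest linear sequence: 4 steps (steps 1, 2, 4, 5); the ring A branch is 3 steps (3, 4, 5).

**Steps most likely to fail**

Step 4 (key coupling). This is the largest risk in the route. An ortho silyloxy group of ring A may attack the enolonium carbon and give a benzofuran-3(2H)-one. The TBS enol ether is less precedented than a TMS enol ether. The prenyl alkene of 6 is a second, weaker nucleophile. KHF2 may also touch the TIPS ether. The fallback keeps the same bond construction but moves it to a ketone whose ortho oxygen is locked in ring C; it sets out from arene 6. Commercial 5,7-dihydroxychroman-4-one F1 is persilylated (TBSOTf, Et3N, CH2Cl2) to 4,5,7-tris(tert-butyldimethylsilyloxy)-2H-chromene F2. PhI(OH)OTs/BF3·OEt2 at −78 °C gives the chromanone enolonium tosylate F3, which is captured by 6 to give the racemic silylated isoflavanone F4. TMSOTf/Et3N converts this into the isoflavanone TMS enol ether F5, and Pd(OAc)2 in MeCN (Saegusa–Ito oxidation) gives the fully silylated isoflavone F6. TBAF/AcOH removes the three silyl groups and the sequence comes back to the route at 16.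

Step 5 (ring C closure). The three free phenols consume Bredereck's reagent, and the phloroglucinol ring may be C-aminomethylenated. Early loss of TIPS would open a benzofuran pathway. The fallback installs the one-carbon unit before the phenols are unmasked; it sets out from 11, which is purified after the coupling instead of being treated with KHF2. Bredereck's reagent in toluene at 90 °C converts the non-phenolic ketone into the fully silylated enaminone F7. KHF2/MeOH then frees the ring A phenols, which gives 14, where the route is rejoined (closure to 15 and TBAF as before).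

Step 2 (prenylation). Risks are incomplete or misdirected lithiation and some SN2' (reverse-prenyl) product. The fallback separates C–C bond formation from the alkene substitution pattern; it sets out from 3. Aryllithium 5 is quenched with allyl bromide, which has no regiochemical ambiguity, to give the allyl arene F8. Cross-metathesis with 2-methylbut-2-ene (second-generation Grubbs catalyst, CH2Cl2, 40 °C) turns allyl into prenyl and comes back to the route at 6.

**Further compounds**
F1 | step 4 | 5,7-dihydroxychroman-4-one (bought) | O=C1CCOc2cc(O)cc(O)c12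
F2 | step 4 | 4,5,7-tris(tert-butyldimethylsilyloxy)-2H-chromene | CC(C)(C)[Si](C)(C)OC1=CCOc2cc(O[Si](C)(C)C(C)(C)C)cc(O[Si](C)(C)C(C)(C)C)c12
F3 | step 4 | [5,7-bis(tert-butyldimethylsilyloxy)-4-oxochroman-3-yl](phenyl)-λ3-iodanyl 4-methylbenzenesulfonate (chromanone enolonium tosylate, drawn carbon-bound) | Cc1ccc(cc1)S(=O)(=O)OI(C1COc2cc(O[Si](C)(C)C(C)(C)C)cc(O[Si](C)(C)C(C)(C)C)c2C1=O)c1ccccc1
F4 | step 4 | racemic 5,7-bis(tert-butyldimethylsilyloxy)-3-[2,4-dimethoxy-3-(3-methylbut-2-en-1-yl)-6-(triisopropylsilyloxy)phenyl]chroman-4-one | O=C1C(c2c(OC)c(CC=C(C)C)c(OC)cc2O[Si](C(C)C)(C(C)C)C(C)C)COc2cc(O[Si](C)(C)C(C)(C)C)cc(O[Si](C)(C)C(C)(C)C)c12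
F5 | step 4 | 5,7-bis(tert-butyldimethylsilyloxy)-3-[2,4-dimethoxy-3-(3-methylbut-2-en-1-yl)-6-(triisopropylsilyloxy)phenyl]-4-(trimethylsilyloxy)-2H-chromene | C[Si](C)(C)OC1=C(c2c(OC)c(CC=C(C)C)c(OC)cc2O[Si](C(C)C)(C(C)C)C(C)C)COc2cc(O[Si](C)(C)C(C)(C)C)cc(O[Si](C)(C)C(C)(C)C)c12
F6 | step 4 | 5,7-bis(tert-butyldimethylsilyloxy)-3-[2,4-dimethoxy-3-(3-methylbut-2-en-1-yl)-6-(triisopropylsilyloxy)phenyl]-4H-chromen-4-one | COc1cc(O[Si](C(C)C)(C(C)C)C(C)C)c(-c2coc3cc(O[Si](C)(C)C(C)(C)C)cc(O[Si](C)(C)C(C)(C)C)c3c2=O)c(OC)c1CC=C(C)C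
F7 | step 5 | 3-(dimethylamino)-2-[2,4-dimethoxy-3-(3-methylbut-2-en-1-yl)-6-(triisopropylsilyloxy)phenyl]-1-[2,4,6-tris(tert-butyldimethylsilyloxy)phenyl]prop-2-en-1-one | CN(C)C=C(C(=O)c1c(O[Si](C)(C)C(C)(C)C)cc(O[Si](C)(C)C(C)(C)C)cc1O[Si](C)(C)C(C)(C)C)c1c(OC)c(CC=C(C)C)c(OC)cc1O[Si](C(C)C)(C(C)C)C(C)C
F8 | step 2 | [3,5-dimethoxy-4-(prop-2-en-1-yl)phenoxy]tri(propan-2-yl)silane | COc1cc(O[Si](C(C)C)(C(C)C)C(C)C)cc(OC)c1CC=C
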